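(The runs stem from a simulated flask with made-up constants, noise included.)

| flask | substrate | reagent | remark | time |
|---|---|---|---|---|
| north-west | 0.40 M | 0.40 M | run made earlier |  |
| east | 0.20 M | 0.40 M | run made earlier |  |
| north-east | 0.30 M | 0.40 M | run made earlier |  |
| south | 0.40 M | 0.80 M | run made earlier |  |
| grey | 0.40 M | 0.400 M | everything together at the start | 15 h |
| amber | 0.40 M (fed, over 6.0 h) | 0.400 M | all else is in the flask from the start; the feed brings no volume worth counting | 15 h |
| red | 0.40 M | 0.400 M (fed, over 6.0 h) | all else is in the flask from the start; the feed brings no volume worth counting | 15 h |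

- north-west (time / h: target / %, over-reaction product / %, substrate / %): 0.667: 5.6, 0.4, 84.6; 1.33: 20.8, 1.1, 63.3; 2.50: 47.7, 2.9, 30.5; 5.00: 64.4, 7.3, 8.5; 10.0: 66.0, 11.3, 2.2
- east (time / h: target / %, over-reaction product / %, substrate / %): 1.33: 11.3, 0.5, 80.1; 2.50: 30.0, 2.5, 54.7; 4.00: 52.1, 6.3, 25.8; 8.00: 62.5, 18.5, 2.8; 15.0: 49.6, 34.8, 0
- north-east (time / h: target / %, over-reaction product / %, substrate / %): 1.33: 15.6, 0.7, 71.0; 4.00: 60.1, 6.5, 16.0; 8.00: 65.4, 14.8, 2.4; 10.0: 63.1, 17.4, 0.6; 15.0: 57.3, 24.2, 0
- south (time / h: target / %, over-reaction product / %, substrate / %): 1.33: 66.4, 5.2, 18.5; 4.00: 67.8, 22.2, 0; 8.00: 50.9, 39.2, 0; 10.0: 45.2, 44.7, 0; 15.0: 34.1, 55.3, 0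

(standard deviation of a reading: 0.3 percentage points)

1. the flask that comes out highest in share of target in target plus over-reaction product, or "all alike" when all lie within 1.5 percentage points (grey / amber / red / all alike)
2. share of target in target plus over-reaction product at the end, grey
3. share of target in target plus over-reaction product at the end, amber
4. share of target in target plus over-reaction product at the end, red

**Faster, yet poorer.** Set beside the north-west run, the south run with 0.80 M of reagent held 66.4% of target against 20.8% at 1.33 h, yet at 10.0 h its share of target in target plus over-reaction product was lower, 50.3% against 85.4%.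

**Loss per target.** In the south run, with substrate at 0% from 4.00 h, target fell 34 percentage points while over-reaction product rose 33 points, so we read target as going over one for one; counting one reagent in each target and two in each over-reaction product, we take c(reagent) from 0.351 M to 0.221 M. The logarithmic fall of target, divided by time and mean c(reagent), reads 6.06 × 10⁻⁵ M⁻¹ s⁻¹: this over-reaction constant, the fraction of target lost per unit time for each molar of reagent, times c(reagent) makes a pseudo-first-order constant. At 10.0 h that constant reads 0.0571 h⁻¹ in the south run against 0.00995 h⁻¹ in the north-west run, which clears up the puzzle.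

**Our reckoning.** We carry grey on from the north-west run at 10.0 h, counting the remaining substrate as target and holding that rate, so over-reaction takes a further 3.29% of the substrate charged, and the share ends at 81.7%.

**Forecast and result.** The forecast gave grey 82.5%, 0.80 points above ours, amber 86% and red 70%, naming amber highest, and said of red that “excess reagent remains to over-react it”. The flasks gave grey 82.1%, amber 86.7% and red 72.9%, with amber highest.

    reagent + target → over-reaction product (k = 6.20 × 10⁻⁵ M⁻¹ s⁻¹)
    substrate + reagent + released group → target + 2 released group (k = 0.00430 M⁻² s⁻¹)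
    substrate + reagent → target + released group (k = 3.00 × 10⁻⁵ M⁻¹ s⁻¹)
    2 substrate → self-condensation product (k = 5.60 × 10⁻⁵ M⁻¹ s⁻¹)

**Red in order.** In red, self-condensation ran while substrate stood, with 99.7% of its turnover up to 15.0 h done by 7.50 h, when its product held 42.3% of the substrate charged. In red, over-reaction ran on with the reagent remaining, half its turnover up to 15.0 h done by 8.84 h, and at that time c(reagent) of 0.108 M gives a loss of 0.0237 h⁻¹. In the neighbour of red charged with 0.10 M of reagent, 39.0% of that charge stood at 15.0 h, giving 0.00852 h⁻¹, and its share was 92.5%.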